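The α-methylene-γ-butyrolactone ring is removed as one C3O2 unit, 2-bromoacrylic acid, from an acyclic (4E,6Z)-diene that bears a free C8 hydroxyl. One palladium-catalysed heteroannulation joins C11 to C7 and the carboxylate oxygen to C6, and it delivers the exocyclic methylene ready-made. It exploits that C6 of the lactone ring is bonded to C5 of the C4–C5 oxirane ring. Before epoxidation C4=C5–C6=C7 is a conjugated diene, so carbopalladation at C7 leaves an allylpalladium unit that the acid can close only at C6. The C8 carbinol and the Z geometry of C6=C7 control C7 and C6. Ring-closing metathesis then forms the ten-membered ring at (Z)-C1=C10, and one peracid operation installs both oxiranes.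

Key step: step 7

Numbering: germacrane numbering of the target is used for all intermediates (ring C1–C10; C14 on C10; C15 on C4; lactone O on C6, C11 on C7, C12 carbonyl, C13 exocyclic methylene).
Remark: the SMILES places C2 and C9 cis on the C1–C10 oxirane and C3 and C6 trans on the C4–C5 oxirane, so the olefin precursors are taken as (Z)-C1=C10 and (E)-C4=C5.

Step 1
Reactants: 1 (E)-crotonaldehyde; 2 allenylboronic acid pinacol ester
Product: 4 (4S,5E)-hept-5-en-1-yn-4-ol, via boronate ester 3 (not isolated)
Conditions: (S)-3,3'-bis(2,4,6-triisopropylphenyl)-BINOL hydrogen phosphate [(S)-TRIP, 5 mol %], 4 Å MS, toluene, −20 °C; aqueous work-up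
Reagents that add atoms: none
Why: Chiral-phosphoric-acid-catalysed propargylboration runs through a closed six-membered SE2' transition state in which the (S)-catalyst is expected to expose the Si face of the enal and set C2 as S, and the E-propenyl group is kept as a metathesis handle that is disubstituted and therefore sluggish toward palladium insertion in step 7.

Step 2
Reactants: 4 (4S,5E)-hept-5-en-1-yn-4-ol
Product: 6 (1E,4S,5E)-1-iodo-2-methylhepta-1,5-dien-4-ol, via alkenylalane 5 (not isolated)
Conditions: AlMe3, Cp2ZrCl2 (25 mol %), CH2Cl2, 0 °C to rt; then I2, THF, −30 °C; aq. Rochelle salt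
Reagents that add atoms: trimethylaluminium C[Al](C)C; iodine [I][I]
Why: Negishi carboalumination adds methyl and aluminium syn to the terminal alkyne with aluminium at the terminus, and iodinolysis with retention gives the E-iodide that fixes the geometry of C4=C5, while the internal propenyl olefin and the aluminium alkoxide stay inert.

Step 3
Reactants: 6 (1E,4S,5E)-1-iodo-2-methylhepta-1,5-dien-4-ol
Product: 7 tert-butyl{[(1E,4S,5E)-1-iodo-2-methylhepta-1,5-dien-4-yl]oxy}dimethylsilane
Conditions: TBSCl, imidazole, DMF, rt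
Reagents that add atoms: tert-butyldimethylsilyl chloride CC(C)(C)[Si](C)(C)Cl
Why: Standard silyl ether formation masks the C2 hydroxyl so that only the C8 hydroxyl is free for facial control in step 7 and for acylation in step 8.

Step 4
Reactants: 8 3-(trimethylsilyl)prop-2-ynal; 9 2-methylallylmagnesium chloride
Product: 13 (3S)-5-methylhex-5-en-1-yn-3-ol, via methallylborane 10 (not isolated), via borinate 11 (not isolated), via silylalkynol 12 (not isolated)
Conditions: 9, (−)-B-methoxydiisopinocampheylborane, Et2O, 0 °C to rt; 8, −78 °C; NaOH, H2O2, 0 °C; crude, K2CO3 (cat.), MeOH, rt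
Reagents that add atoms: none
Why: In this Brown asymmetric allylboration the borane 10 adds through a chair-like six-membered transition state in which the isopinocampheyl groups derived from (+)-α-pinene expose the Si face of the ynal and set C8 as S, and alkaline methanol then cleaves the labile alkynyl–silicon bond of the crude carbinol.

Step 5
Reactants: 7 silyl-protected alkenyl iodide; 13 (3S)-5-methylhex-5-en-1-yn-3-ol
Product: 14 (4S,7E,10S,11E)-10-[(tert-butyldimethylsilyl)oxy]-2,8-dimethyltrideca-1,7,11-trien-5-yn-4-ol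
Conditions: PdCl2(PPh3)2 (3 mol %), CuI (6 mol %), Et3N, THF, rt
Reagents that add atoms: none
Why: Sonogashira coupling joins C5 to C6 with retention of the E geometry of the alkenyl iodide and tolerates the free propargylic hydroxyl, the silyl ether and the isolated olefins at room temperature.

Step 6
Reactants: 14 enyne
Product: 15 (4S,5Z,7E,10S,11E)-10-[(tert-butyldimethylsilyl)oxy]-2,8-dimethyltrideca-1,5,7,11-tetraen-4-ol
Conditions: Zn(Cu/Ag) couple [Zn dust, Cu(OAc)2, AgNO3], MeOH–H2O 1:1, rt to 40 °C
Reagents that add atoms: none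
Why: Boland reduction with activated zinc delivers both hydrogens to one face of a conjugated, hydroxyl-flanked alkyne only, so the Z-C6=C7 olefin should form without change at the isolated olefins or at E-C4=C5.

Step 7
Reactants: 15 (5Z,7E)-dienol; 16 2-bromoacrylic acid
Product: 18 (4R,5R)-5-{(1E,4S,5E)-4-[(tert-butyldimethylsilyl)oxy]-2-methylhepta-1,5-dien-1-yl}-4-[(1S)-1-hydroxy-3-methylbut-3-en-1-yl]-3-methylideneoxolan-2-one, via allylpalladium chloride 17 (not isolated)
Conditions: Pd(OAc)2 (10 mol %), PPh3 (20 mol %), n-Bu4NCl, Na2CO3, DMF, 70 °C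
Reagents that add atoms: none
Why: This is a Larock-type heteroannulation of a 1,3-diene by a vinylic halide that carries its own nucleophile: zerovalent palladium inserts into the C–Br bond of 16, the 1-carboxyvinylpalladium species adds syn across C6=C7 with carbon going to C7, and the resulting η3-allyl unit C4–C5–C6 (17) is displaced at C6 by the pendant carboxylate. The lactone ring closes in a 5-exo mode on the near allyl terminus, whereas attack at C4 would need a seven-membered ring and a fully substituted carbon. C7 is set by the C8 carbinol: allylic 1,3-strain in the Z-olefin holds H8 in the olefin plane, so palladium should bind the face that carries the small, hydrogen-bonding hydroxyl and not the face shielded by the C9 methallyl chain. C6 is set by olefin geometry: syn carbopalladation followed by anti attack of a carboxylate that chloride keeps off the metal amounts to anti addition to a Z-olefin, which gives the trans-4,5-disubstituted lactone, and the E geometry of C4=C5 is carried through the syn-allyl. The step needs diene-over-olefin and C7-over-C4 selectivity: only the diene can end as a stabilised allyl complex, the isolated olefins are disubstituted and poor partners for intermolecular insertion, and C4 is fully substituted.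

Step 8
Reactants: 18 hydroxy lactone; 19 angelic acid [(Z)-2-methylbut-2-enoic acid]
Product: 21 C8 angelate of 18 (2S,6R,7R,8S), via mixed anhydride 20 (not isolated)
Conditions: 19, 2,4,6-trichlorobenzoyl chloride, Et3N, toluene, rt; then 18, 80 °C
Reagents that add atoms: none
Why: Yamaguchi-type mixed-anhydride esterification acylates the only free hydroxyl with retention at C8, and the absence of a nucleophilic pyridine catalyst avoids the addition–elimination path that turns angelates into tiglates.

Step 9
Reactants: 21 silyl-protected angelate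
Product: 22 C2 alcohol (2S,6R,7R,8S), the seco-triene angelate
Conditions: HF·pyridine, THF, 0 °C to rt
Reagents that add atoms: none
Why: Fluoride-mediated desilylation under mildly acidic conditions frees the C2 hydroxyl without acyl migration, ester cleavage or conjugate addition to C13.

Step 10
Reactants: 22 seco-triene angelate
Product: 23 (1(10)Z,4E)-8-angeloyloxy-2-hydroxygermacra-1(10),4,11(13)-trien-12,6-olide (2S,6R,7R,8S)
Conditions: second-generation Hoveyda–Grubbs catalyst (15 mol %), 2,6-dichloro-1,4-benzoquinone (30 mol %), toluene (1 mM), 80 °C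
Reagents that add atoms: none
Why: In this ring-closing metathesis the catalyst loads on the propenyl terminus next to the activating free allylic hydroxyl and closes onto the 1,1-disubstituted C10 olefin with loss of propene, strain in a ten-membered ring that already holds E-C4=C5 and the trans-fused lactone allows only the Z geometry at C1=C10, E-C4=C5 rules out a six-membered closure, and the electron-poor C11=C13 and angelate olefins are poor partners.

Step 11
Reactants: 23 macrocyclic trienolide
Product: 25 target (1R,2S,4R,5R,6S,7R,8S,10S)-8-angeloyloxy-1,10:4,5-diepoxy-2-hydroxygermacr-11(13)-en-12,6-olide, via monoepoxide 24 (not isolated)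
Conditions: mCPBA (2.5 equiv), CH2Cl2, 0 °C to rt
Reagents that add atoms: meta-chloroperoxybenzoic acid O=C(OO)c1cccc(Cl)c1
Why: Prilezhaev epoxidation attacks only the two electron-rich trisubstituted olefins: at C1=C10 allylic 1,3-strain places H2 in the olefin plane, so the hydrogen-bonding C2 hydroxyl and the open outer face of the ring coincide and should give the (1R,10S)-cis-oxirane, and at C4=C5 H6 eclipses C15, so the outer face syn to the lactone oxygen should give the (4R,5R)-trans-oxirane, while the conjugated C11=C13 and angelate olefins are inert to peracid.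

Compound list
1 | (E)-crotonaldehyde | C/C=C/C=O | starting material
2 | allenylboronic acid pinacol ester | C=C=CB1OC(C)(C)C(C)(C)O1 | starting material
3 | 2-{[(4S,5E)-hept-5-en-1-yn-4-yl]oxy}-4,4,5,5-tetramethyl-1,3,2-dioxaborolane | C#CC[C@H](OB1OC(C)(C)C(C)(C)O1)/C=C/C | intermediate
4 | (4S,5E)-hept-5-en-1-yn-4-ol | C#CC[C@H](O)/C=C/C | intermediate
5 | (E)-alkenyldimethylalane, dimethylaluminium alkoxide of the C2 oxygen | C[Al](C)/C=C(\C)C[C@H](O[Al](C)C)/C=C/C | intermediate
6 | (1E,4S,5E)-1-iodo-2-methylhepta-1,5-dien-4-ol | I/C=C(\C)C[C@H](O)/C=C/C | intermediate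
7 | tert-butyl{[(1E,4S,5E)-1-iodo-2-methylhepta-1,5-dien-4-yl]oxy}dimethylsilane | I/C=C(\C)C[C@H](O[Si](C)(C)C(C)(C)C)/C=C/C | intermediate
8 | 3-(trimethylsilyl)prop-2-ynal | C[Si](C)(C)C#CC=O | starting material
9 | 2-methylallylmagnesium chloride | C=C(C)C[Mg]Cl | starting material
10 | B-(2-methylallyl)diisopinocampheylborane, (+)-α-pinene series | C=C(C)CB([C@@H]1C[C@@H]2C[C@H]([C@H]1C)C2(C)C)[C@@H]1C[C@@H]2C[C@H]([C@H]1C)C2(C)C | intermediate
11 | diisopinocampheylborinate of 12 | C=C(C)C[C@H](OB([C@@H]1C[C@@H]2C[C@H]([C@H]1C)C2(C)C)[C@@H]1C[C@@H]2C[C@H]([C@H]1C)C2(C)C)C#C[Si](C)(C)C | intermediate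
12 | (3S)-5-methyl-1-(trimethylsilyl)hex-5-en-1-yn-3-ol | C=C(C)C[C@H](O)C#C[Si](C)(C)C | intermediate
13 | (3S)-5-methylhex-5-en-1-yn-3-ol | C=C(C)C[C@H](O)C#C | intermediate
14 | (4S,7E,10S,11E)-10-[(tert-butyldimethylsilyl)oxy]-2,8-dimethyltrideca-1,7,11-trien-5-yn-4-ol | C=C(C)C[C@H](O)C#C/C=C(\C)C[C@H](O[Si](C)(C)C(C)(C)C)/C=C/C | intermediate
15 | (4S,5Z,7E,10S,11E)-10-[(tert-butyldimethylsilyl)oxy]-2,8-dimethyltrideca-1,5,7,11-tetraen-4-ol | C=C(C)C[C@H](O)/C=C\C=C(/C)C[C@H](O[Si](C)(C)C(C)(C)C)/C=C/C | intermediate
16 | 2-bromoacrylic acid | C=C(Br)C(=O)O | starting material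
17 | η3-allylpalladium chloride over C4–C6, drawn in its C6-σ form, C11 already bonded to C7 | C=C(C(=O)O)[C@@H]([C@@H]([Pd]Cl)/C=C(\C)C[C@H](O[Si](C)(C)C(C)(C)C)/C=C/C)[C@@H](O)CC(C)=C | intermediate
18 | (4R,5R)-5-{(1E,4S,5E)-4-[(tert-butyldimethylsilyl)oxy]-2-methylhepta-1,5-dien-1-yl}-4-[(1S)-1-hydroxy-3-methylbut-3-en-1-yl]-3-methylideneoxolan-2-one | C=C1C(=O)O[C@H](/C=C(\C)C[C@H](O[Si](C)(C)C(C)(C)C)/C=C/C)[C@H]1[C@@H](O)CC(C)=C | intermediate
19 | angelic acid, (Z)-2-methylbut-2-enoic acid | C/C=C(/C)C(=O)O | starting material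
20 | angelic 2,4,6-trichlorobenzoic anhydride | C/C=C(/C)C(=O)OC(=O)c1c(Cl)cc(Cl)cc1Cl | intermediate
21 | C8 angelate of 18, (2S,6R,7R,8S) | C=C1C(=O)O[C@H](/C=C(\C)C[C@H](O[Si](C)(C)C(C)(C)C)/C=C/C)[C@H]1[C@@H](OC(=O)/C(C)=C\C)CC(C)=C | intermediate
22 | C2 alcohol from 21, (2S,6R,7R,8S) | C=C1C(=O)O[C@H](/C=C(\C)C[C@H](O)/C=C/C)[C@H]1[C@@H](OC(=O)/C(C)=C\C)CC(C)=C | intermediate
23 | (1(10)Z,4E)-8-angeloyloxy-2-hydroxygermacra-1(10),4,11(13)-trien-12,6-olide, (2S,6R,7R,8S) | C=C1C(=O)O[C@@H]2/C=C(\C)C[C@H](O)/C=C(/C)C[C@H](OC(=O)/C(C)=C\C)[C@@H]12 | intermediate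
24 | (1R,10S)-1,10-epoxide of 23, (1R,2S,6R,7R,8S,10S) | C=C1C(=O)O[C@@H]2/C=C(\C)C[C@H](O)[C@H]3O[C@@]3(C)C[C@H](OC(=O)/C(C)=C\C)[C@@H]12 | intermediate
25 | (1R,2S,4R,5R,6S,7R,8S,10S)-8-angeloyloxy-1,10:4,5-diepoxy-2-hydroxygermacr-11(13)-en-12,6-olide, CNP0388761.1 | C=C1C(=O)O[C@H]2[C@H]1[C@@H](OC(=O)/C(C)=C\C)C[C@]1(C)O[C@@H]1[C@@H](O)C[C@@]1(C)O[C@H]21 | target

Total step count: 11. Longest linear sequence: 10 steps (1, 2, 3, 5, 6, 7, 8, 9, 10, 11).

Steps most likely to fail

Step 7. The palladium species may bind the diene on the face anti to the C8 oxygen, so facial selectivity at C7 may be poor or reversed. Insertion into an isolated olefin may also erode the conversion. The fallback turns a preference for the anti face to use by entering with the C8 epimer and correcting C8 during esterification.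
- It sets out from 8 and 9. (+)-B-Methoxydiisopinocampheylborane gives the enantiomeric B-(2-methylallyl)diisopinocampheylborane F1, which adds to 8 to give the borinate F2.
- Alkaline peroxide gives the (3R)-silylalkynol F3, and methanolysis gives (3R)-5-methylhex-5-en-1-yn-3-ol F4.
- Sonogashira coupling with 7 gives the (4R)-enyne F5, and Boland reduction gives the (4R,5Z,7E)-dienol F6.
- Annulation with 16 under the conditions of step 7 passes through the allylpalladium chloride F7 to the (1R)-hydroxyalkyl lactone F8, which has C6 and C7 as in 18.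
- Mitsunobu esterification of F8 with 19 (PPh3, DIAD, toluene, 0 °C) inverts C8 and comes back to the route at 21.

Step 10. Folding of 22 into the strained ring may be slow, so oligomerisation through the propenyl terminus or ruthenium-hydride isomerisation of the free allylic alcohol may outrun closure. The fallback closes the ring at another intermediate, before the bulky ester sits next to the arm that has to fold and while the allylic oxygen is still silylated.
- It sets out from 18. Ring-closing metathesis gives (1(10)Z,4E)-2-(tert-butyldimethylsilyloxy)-8-hydroxygermacra-1(10),4,11(13)-trien-12,6-olide F9.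
- Acylation with 19 by way of 20 gives its 8-angelate F10.
- HF·pyridine comes back to the route at 23.

Step 11. Facial selectivity at C4=C5 may be poor. The acid formed in the flask may also trigger transannular attack of C4=C5 on the first oxirane. The fallback replaces substrate control by reagent control under buffered conditions.
- It sets out from 23. One equivalent of mCPBA at −20 °C is used, and 24 is isolated.
- Shi epoxidation of 24 (D-fructose-derived ketone, KHSO5, K2CO3 buffer, MeCN–dimethoxymethane–water, 0 °C) follows. Its spiro transition state is expected to give the (R,R)-oxirane from an E-trisubstituted olefin, and this comes back to the route at 25.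

Further compounds
F1 | step 7 | B-(2-methylallyl)diisopinocampheylborane, (−)-α-pinene series | C=C(C)CB([C@H]1C[C@H]2C[C@@H]([C@@H]1C)C2(C)C)[C@H]1C[C@H]2C[C@@H]([C@@H]1C)C2(C)C
F2 | step 7 | diisopinocampheylborinate of F3 | C=C(C)C[C@@H](OB([C@H]1C[C@H]2C[C@@H]([C@@H]1C)C2(C)C)[C@H]1C[C@H]2C[C@@H]([C@@H]1C)C2(C)C)C#C[Si](C)(C)C
F3 | step 7 | (3R)-5-methyl-1-(trimethylsilyl)hex-5-en-1-yn-3-ol | C=C(C)C[C@@H](O)C#C[Si](C)(C)C
F4 | step 7 | (3R)-5-methylhex-5-en-1-yn-3-ol | C=C(C)C[C@@H](O)C#C
F5 | step 7 | (4R,7E,10S,11E)-10-[(tert-butyldimethylsilyl)oxy]-2,8-dimethyltrideca-1,7,11-trien-5-yn-4-ol | C=C(C)C[C@@H](O)C#C/C=C(\C)C[C@H](O[Si](C)(C)C(C)(C)C)/C=C/C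
F6 | step 7 | (4R,5Z,7E,10S,11E)-10-[(tert-butyldimethylsilyl)oxy]-2,8-dimethyltrideca-1,5,7,11-tetraen-4-ol | C=C(C)C[C@@H](O)/C=C\C=C(/C)C[C@H](O[Si](C)(C)C(C)(C)C)/C=C/C
F7 | step 7 | η3-allylpalladium chloride of the 8R series, drawn in its C6-σ form | C=C(C(=O)O)[C@@H]([C@@H]([Pd]Cl)/C=C(\C)C[C@H](O[Si](C)(C)C(C)(C)C)/C=C/C)[C@H](O)CC(C)=C
F8 | step 7 | (4R,5R)-5-{(1E,4S,5E)-4-[(tert-butyldimethylsilyl)oxy]-2-methylhepta-1,5-dien-1-yl}-4-[(1R)-1-hydroxy-3-methylbut-3-en-1-yl]-3-methylideneoxolan-2-one | C=C1C(=O)O[C@H](/C=C(\C)C[C@H](O[Si](C)(C)C(C)(C)C)/C=C/C)[C@H]1[C@H](O)CC(C)=C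
F9 | step 10 | (1(10)Z,4E)-2-(tert-butyldimethylsilyloxy)-8-hydroxygermacra-1(10),4,11(13)-trien-12,6-olide, (2S,6R,7R,8S) | C=C1C(=O)O[C@@H]2/C=C(\C)C[C@H](O[Si](C)(C)C(C)(C)C)/C=C(/C)C[C@H](O)[C@@H]12
F10 | step 10 | 8-angelate of F9 | C=C1C(=O)O[C@@H]2/C=C(\C)C[C@H](O[Si](C)(C)C(C)(C)C)/C=C(/C)C[C@H](OC(=O)/C(C)=C\C)[C@@H]12
F0 | step 11 | none | none
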